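**Strategy**

Ring A is the benzoate ring (C1 CO2Me, C2 O-prenyl, C4 CH3, C6 aryloxy) and ring B the benzyl alcohol ring. The plan cuts two neighbouring bonds of ring A at once: C6–O of the diaryl ether and C1–carboxyl. This contiguous C2-alkoxy/C1-carboxyl/C6-aryloxy array is what a 3-alkoxybenzyne delivers when its remote carbon accepts a nucleophile and its near carbon an electrophile. One operation therefore joins the ring B phenoxide, the C1–C6 aryne of ring A and CO2 to the complete 2-aryloxybenzoic acid. The precursors are an ortho-silyl aryl triflate from orcinol and a silyl-protected salicyl alcohol from 2-hydroxy-5-methoxybenzaldehyde.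

Key step: step 11

Remark: the target is achiral, so no stereocentre has to be set. The structures of the silyl triflate, the ring B phenol and the coupled acid were checked atom by atom against the target and needed no correction. As design changes, the phenoxide is preformed with KH (no proton donor is left behind) and the coupling is run in THF with KF/18-crown-6.

**Route**

Step 1
Reactants: 1 orcinol; 2 prenyl bromide
Product: 3 3-methyl-5-(3-methylbut-2-enyloxy)phenol
Conditions: 1 (3 equiv), 2 (1 equiv), K2CO3, acetone, reflux
Reagents that add atoms: none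
Why: Williamson etherification of a phenoxide with an allylic bromide; a threefold excess of the cheap, water-soluble diol should hold back the bis-ether and K2CO3 in acetone favours O- over C-alkylation.

Step 2
Reactants: 3 3-methyl-5-(3-methylbut-2-enyloxy)phenol
Product: 4 3-methyl-5-(3-methylbut-2-enyloxy)phenyl N,N-diethylcarbamate
Conditions: Et2NCOCl, K2CO3, MeCN, reflux
Reagents that add atoms: N,N-diethylcarbamoyl chloride, CCN(CC)C(Cl)=O
Why: O-carbamoylation of a phenoxide by an acyl chloride (nucleophilic acyl substitution) installs the directing group for the metalation.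

Step 3
Reactants: 4 3-methyl-5-(3-methylbut-2-enyloxy)phenyl N,N-diethylcarbamate
Product: 6 5-methyl-3-(3-methylbut-2-enyloxy)-2-(trimethylsilyl)phenyl N,N-diethylcarbamate, via C2-aryllithium 5 (not isolated)
Conditions: LiN(iPr)2 (1.3 equiv), Me3SiCl (1.5 equiv, present during metalation), THF, −78 °C
Reagents that add atoms: chlorotrimethylsilane, C[Si](C)(C)Cl
Why: Directed ortho metalation with in situ silyl quench: C2 lies between the carbamate and ether oxygens and is the most acidic ring position, LiN(iPr)2 is too weak a base to attack the allylic OCH2 of the prenyl ether, and Me3SiCl traps the aryllithium at −78 °C before the carbamoyl group can migrate.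

Step 4
Reactants: 6 5-methyl-3-(3-methylbut-2-enyloxy)-2-(trimethylsilyl)phenyl N,N-diethylcarbamate
Product: 7 5-methyl-3-(3-methylbut-2-enyloxy)-2-(trimethylsilyl)phenol
Conditions: LiAlH4, THF, 0 → 65 °C; aq. potassium sodium tartrate work-up
Reagents that add atoms: none
Why: Hydride reduction of the carbamate carbonyl (reductive cleavage) releases the phenoxide and reduces the carbamoyl residue to a volatile amine, while the aryl–silicon bond and the prenyl ether are inert to LiAlH4.

Step 5
Reactants: 7 5-methyl-3-(3-methylbut-2-enyloxy)-2-(trimethylsilyl)phenol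
Product: 8 5-methyl-3-(3-methylbut-2-enyloxy)-2-(trimethylsilyl)phenyl trifluoromethanesulfonate
Conditions: PhNTf2, DBU, MeCN, 20 → 40 °C
Reagents that add atoms: N-phenylbis(trifluoromethanesulfonimide), O=S(=O)(N(c1ccccc1)S(=O)(=O)C(F)(F)F)C(F)(F)F
Why: O-sulfonylation of the phenoxide by the mild triflyl donor PhNTf2 under base, conditions that avoid the strong acid that could cause protodesilylation.

Step 6
Reactants: 9 2-hydroxy-5-methoxybenzaldehyde
Product: 10 3-bromo-2-hydroxy-5-methoxybenzaldehyde
Conditions: Br2, NaOAc, AcOH, 20 °C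
Reagents that add atoms: bromine, BrBr
Why: Electrophilic aromatic bromination: with the position para to the hydroxyl blocked by OMe, C3 is ortho to the hydroxyl and meta to the formyl group and should be the only site attacked.

Step 7
Reactants: 10 3-bromo-2-hydroxy-5-methoxybenzaldehyde
Product: 11 2,3-dihydroxy-5-methoxybenzaldehyde
Conditions: NaOH (aq.), Cu powder (cat.), reflux, argon; then HCl to pH 2
Reagents that add atoms: sodium hydroxide, [Na+].[OH-]
Why: Copper-mediated Ullmann-type hydroxylation of an ortho-bromophenoxide, the exchange that converts 5-bromovanillin into 5-hydroxyvanillin, with the aldehyde protected against the alkali as part of the vinylogous phenoxide.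

Step 8
Reactants: 11 2,3-dihydroxy-5-methoxybenzaldehyde; 2 prenyl bromide
Product: 13 2-hydroxy-5-methoxy-3-(3-methylbut-2-enyloxy)benzaldehyde, via disodium catecholate 12 (not isolated)
Conditions: NaH (2.2 equiv), DMSO, 20 °C, argon; then 2 (1.0 equiv); dilute HCl quench
Reagents that add atoms: none
Why: Williamson etherification of the catechol dianion: the C2 oxide is conjugated with and chelated to the formyl group, so the more basic C3 oxide should take up the single equivalent of prenyl bromide.

Step 9
Reactants: 13 2-hydroxy-5-methoxy-3-(3-methylbut-2-enyloxy)benzaldehyde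
Product: 14 2-(hydroxymethyl)-4-methoxy-6-(3-methylbut-2-enyloxy)phenol
Conditions: NaBH4, MeOH, 0 °C; neutral work-up
Reagents that add atoms: none
Why: Hydride reduction of the aldehyde to the primary benzylic alcohol; ethers and alkene are untouched.

Step 10
Reactants: 14 2-(hydroxymethyl)-4-methoxy-6-(3-methylbut-2-enyloxy)phenol
Product: 15 2-(tert-butyldimethylsilyloxymethyl)-4-methoxy-6-(3-methylbut-2-enyloxy)phenol
Conditions: TBSCl (1.05 equiv), imidazole, CH2Cl2, 0 °C
Reagents that add atoms: tert-butyldimethylsilyl chloride, CC(C)(C)[Si](C)(C)Cl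
Why: Silyl ether formation (silylation via the N-silylimidazolium): the primary benzylic hydroxyl should react much faster than the phenol, which is flanked by two ortho substituents.

Step 11
Reactants: 8 5-methyl-3-(3-methylbut-2-enyloxy)-2-(trimethylsilyl)phenyl trifluoromethanesulfonate; 15 2-(tert-butyldimethylsilyloxymethyl)-4-methoxy-6-(3-methylbut-2-enyloxy)phenol; 16 carbon dioxide
Product: 20 2-[2-(tert-butyldimethylsilyloxymethyl)-4-methoxy-6-(3-methylbut-2-enyloxy)phenoxy]-4-methyl-6-(3-methylbut-2-enyloxy)benzoic acid, via potassium phenoxide 17 (not isolated), via ring A aryne 18 (not isolated), via C1 arylpotassium 19 (not isolated)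
Conditions: 15 (1.5 equiv), KH, THF, 0 °C; then KF, 18-crown-6, CO2 (1 atm), 8 (1.0 equiv) added slowly, 0 → 20 °C; cold dilute HCl to pH 4
Reagents that add atoms: none
Why: Proposed new method: KF/18-crown-6 strips Me3Si from 8 and triflate departs, giving aryne 18, in which the electron-withdrawing C2 prenyloxy group polarises the strained triple bond so that phenoxide 17 bonds to C6; the C1 carbanion 19 that results sits between two oxygen-bearing carbons, is inductively stabilised and is intercepted by CO2 to give the carboxylate. The closest known reaction types are the three-component coupling of arynes with nitrogen nucleophiles and CO2 and the meta-selective O-arylation of phenols by 3-alkoxyarynes. No ring is closed and no stereocentre is created. The selectivity needed is O–C6 over O–C1 bonding, which the C2 alkoxy group controls through aryne distortion, and carboxylation ahead of protonation, which is secured by preforming the phenoxide with KH (H2 as the only by-product), by THF in place of acetonitrile and by a CO2-saturated solution. The two ortho substituents of 17 matter little for addition to an aryne, whereas they would slow a metal-catalysed etherification.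

Step 12
Reactants: 20 2-[2-(tert-butyldimethylsilyloxymethyl)-4-methoxy-6-(3-methylbut-2-enyloxy)phenoxy]-4-methyl-6-(3-methylbut-2-enyloxy)benzoic acid
Product: 21 methyl 2-[2-(tert-butyldimethylsilyloxymethyl)-4-methoxy-6-(3-methylbut-2-enyloxy)phenoxy]-4-methyl-6-(3-methylbut-2-enyloxy)benzoate
Conditions: MeI, K2CO3, DMF, 20 °C
Reagents that add atoms: iodomethane, CI
Why: SN2 O-alkylation of the carboxylate, an esterification that does not require attack at the carbonyl group shielded by two ortho substituents.

Step 13
Reactants: 21 methyl 2-[2-(tert-butyldimethylsilyloxymethyl)-4-methoxy-6-(3-methylbut-2-enyloxy)phenoxy]-4-methyl-6-(3-methylbut-2-enyloxy)benzoate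
Product: 22 methyl 2-[2-(hydroxymethyl)-4-methoxy-6-(3-methylbut-2-enyloxy)phenoxy]-4-methyl-6-(3-methylbut-2-enyloxy)benzoate (CNP0561346.0)
Conditions: Bu4NF, AcOH, THF, 0 → 20 °C
Reagents that add atoms: none
Why: Fluoride-induced desilylation driven by the strong Si–F bond, buffered with AcOH so that the liberated alkoxide cannot attack the ester, frees the benzylic alcohol of the achiral target.

**Compound list**

1 | orcinol (5-methylbenzene-1,3-diol) | Cc1cc(O)cc(O)c1 | starting material
2 | prenyl bromide (1-bromo-3-methylbut-2-ene) | CC(C)=CCBr | starting material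
3 | 3-methyl-5-(3-methylbut-2-enyloxy)phenol | Cc1cc(O)cc(OCC=C(C)C)c1 | intermediate
4 | 3-methyl-5-(3-methylbut-2-enyloxy)phenyl N,N-diethylcarbamate | CCN(CC)C(=O)Oc1cc(C)cc(OCC=C(C)C)c1 | intermediate
5 | [2-(diethylcarbamoyloxy)-4-methyl-6-(3-methylbut-2-enyloxy)phenyl]lithium (not isolated) | [Li]c1c(OC(=O)N(CC)CC)cc(C)cc1OCC=C(C)C | intermediate
6 | 5-methyl-3-(3-methylbut-2-enyloxy)-2-(trimethylsilyl)phenyl N,N-diethylcarbamate | CCN(CC)C(=O)Oc1cc(C)cc(OCC=C(C)C)c1[Si](C)(C)C | intermediate
7 | 5-methyl-3-(3-methylbut-2-enyloxy)-2-(trimethylsilyl)phenol | Cc1cc(O)c([Si](C)(C)C)c(OCC=C(C)C)c1 | intermediate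
8 | 5-methyl-3-(3-methylbut-2-enyloxy)-2-(trimethylsilyl)phenyl trifluoromethanesulfonate | CC(C)=CCOc1cc(C)cc(OS(=O)(=O)C(F)(F)F)c1[Si](C)(C)C | intermediate
9 | 2-hydroxy-5-methoxybenzaldehyde | COc1ccc(O)c(C=O)c1 | starting material
10 | 3-bromo-2-hydroxy-5-methoxybenzaldehyde | COc1cc(Br)c(O)c(C=O)c1 | intermediate
11 | 2,3-dihydroxy-5-methoxybenzaldehyde | COc1cc(O)c(O)c(C=O)c1 | intermediate
12 | disodium 3-formyl-5-methoxybenzene-1,2-diolate (not isolated) | [Na+].[Na+].COc1cc([O-])c([O-])c(C=O)c1 | intermediate
13 | 2-hydroxy-5-methoxy-3-(3-methylbut-2-enyloxy)benzaldehyde | COc1cc(OCC=C(C)C)c(O)c(C=O)c1 | intermediate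
14 | 2-(hydroxymethyl)-4-methoxy-6-(3-methylbut-2-enyloxy)phenol | COc1cc(CO)c(O)c(OCC=C(C)C)c1 | intermediate
15 | 2-(tert-butyldimethylsilyloxymethyl)-4-methoxy-6-(3-methylbut-2-enyloxy)phenol | COc1cc(CO[Si](C)(C)C(C)(C)C)c(O)c(OCC=C(C)C)c1 | intermediate
16 | carbon dioxide | O=C=O | starting material
17 | potassium 2-(tert-butyldimethylsilyloxymethyl)-4-methoxy-6-(3-methylbut-2-enyloxy)phenoxide (not isolated) | [K+].COc1cc(CO[Si](C)(C)C(C)(C)C)c([O-])c(OCC=C(C)C)c1 | intermediate
18 | 5-methyl-3-(3-methylbut-2-enyloxy)benzyne, the C1–C6 aryne of ring A (not isolated) | CC(C)=CCOC1=CC(C)=CC#C1 | intermediate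
19 | {2-[2-(tert-butyldimethylsilyloxymethyl)-4-methoxy-6-(3-methylbut-2-enyloxy)phenoxy]-4-methyl-6-(3-methylbut-2-enyloxy)phenyl}potassium (not isolated) | [K]c1c(OCC=C(C)C)cc(C)cc1Oc1c(CO[Si](C)(C)C(C)(C)C)cc(OC)cc1OCC=C(C)C | intermediate
20 | 2-[2-(tert-butyldimethylsilyloxymethyl)-4-methoxy-6-(3-methylbut-2-enyloxy)phenoxy]-4-methyl-6-(3-methylbut-2-enyloxy)benzoic acid | OC(=O)c1c(OCC=C(C)C)cc(C)cc1Oc1c(CO[Si](C)(C)C(C)(C)C)cc(OC)cc1OCC=C(C)C | intermediate
21 | methyl 2-[2-(tert-butyldimethylsilyloxymethyl)-4-methoxy-6-(3-methylbut-2-enyloxy)phenoxy]-4-methyl-6-(3-methylbut-2-enyloxy)benzoate | COC(=O)c1c(OCC=C(C)C)cc(C)cc1Oc1c(CO[Si](C)(C)C(C)(C)C)cc(OC)cc1OCC=C(C)C | intermediate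
22 | methyl 2-[2-(hydroxymethyl)-4-methoxy-6-(3-methylbut-2-enyloxy)phenoxy]-4-methyl-6-(3-methylbut-2-enyloxy)benzoate (CNP0561346.0) | COC(=O)c1c(OCC=C(C)C)cc(C)cc1Oc1c(CO)cc(OC)cc1OCC=C(C)C | target

**Step count and risks**

Total steps: 13. Longest linear sequence: 8 steps (steps 1–5 or steps 6–10, followed by steps 11–13).

Steps most likely to fail:

Step 11. The C1 carbanion may be protonated before it meets CO2, by adventitious water or by the allylic OCH2 of the neighbouring prenyl ether. The phenoxide may also be tied up as its carbonate and so capture the aryne too slowly, and fluoride may slowly erode the silyl ether. The fallback builds the same two bonds by known chemistry in the opposite order and sets out from phenol 15. Purchased 3-bromo-5-methylphenol F1 would be O-prenylated with 2 (K2CO3, DMF) to 1-bromo-3-methyl-5-(3-methylbut-2-enyloxy)benzene F2. Deprotonation of F2 with LiN(iPr)2 in THF at −78 °C at the carbon between bromine and the ether oxygen would give [2-bromo-4-methyl-6-(3-methylbut-2-enyloxy)phenyl]lithium F3, which would be acylated with ClCO2Me to methyl 2-bromo-4-methyl-6-(3-methylbut-2-enyloxy)benzoate F4. Ullmann etherification of F4 with 15 (CuI, picolinic acid, K3PO4, DMSO, 90 °C) would then give the silyl-protected ester and come back to the route at 21.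

Step 7. The bromide–hydroxide exchange may stay incomplete, and the electron-rich catechol may be oxidised by air in the hot alkaline medium. The fallback makes the C3–O bond by oxidative rearrangement of a formyl group and sets out from 9. Duff formylation (hexamethylenetetramine, CF3CO2H, reflux, then aqueous HCl) would place a second formyl group on C3 to give 2-hydroxy-5-methoxybenzene-1,3-dicarbaldehyde F5. Dakin oxidation with one equivalent of H2O2 in aqueous NaOH at 0 °C would turn one formyl group into a hydroxyl group and come back to the route at 11, bypassing 10.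

Step 3. Metalation of C2 by the amide base may stay incomplete, or the carbamoyl group may migrate to the lithiated carbon (anionic Fries rearrangement) before silicon arrives; a stronger alkyllithium cannot be used, because it would attack the allylic ether. The fallback introduces silicon before the prenyl ether and sets out from 1. Orcinol would be converted with Et2NCOCl (2.2 equiv, K2CO3, MeCN) into 5-methyl-1,3-phenylene bis(N,N-diethylcarbamate) F6. Metalation with sBuLi/TMEDA in THF at −78 °C would give [2,6-bis(diethylcarbamoyloxy)-4-methylphenyl]lithium F7, and Me3SiCl would give 5-methyl-2-(trimethylsilyl)-1,3-phenylene bis(N,N-diethylcarbamate) F8. LiAlH4 would cleave both carbamates to 5-methyl-2-(trimethylsilyl)benzene-1,3-diol F9, and mono-prenylation with 2 (K2CO3, acetone) would come back to the route at 7.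

Further compounds
F1 | step 11 | 3-bromo-5-methylphenol | Cc1cc(O)cc(Br)c1
F2 | step 11 | 1-bromo-3-methyl-5-(3-methylbut-2-enyloxy)benzene | Cc1cc(Br)cc(OCC=C(C)C)c1
F3 | step 11 | [2-bromo-4-methyl-6-(3-methylbut-2-enyloxy)phenyl]lithium | [Li]c1c(Br)cc(C)cc1OCC=C(C)C
F4 | step 11 | methyl 2-bromo-4-methyl-6-(3-methylbut-2-enyloxy)benzoate | COC(=O)c1c(Br)cc(C)cc1OCC=C(C)C
F5 | step 7 | 2-hydroxy-5-methoxybenzene-1,3-dicarbaldehyde | COc1cc(C=O)c(O)c(C=O)c1
F6 | step 3 | 5-methyl-1,3-phenylene bis(N,N-diethylcarbamate) | CCN(CC)C(=O)Oc1cc(C)cc(OC(=O)N(CC)CC)c1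
F7 | step 3 | [2,6-bis(diethylcarbamoyloxy)-4-methylphenyl]lithium | [Li]c1c(OC(=O)N(CC)CC)cc(C)cc1OC(=O)N(CC)CC
F8 | step 3 | 5-methyl-2-(trimethylsilyl)-1,3-phenylene bis(N,N-diethylcarbamate) | CCN(CC)C(=O)Oc1cc(C)cc(OC(=O)N(CC)CC)c1[Si](C)(C)C
F9 | step 3 | 5-methyl-2-(trimethylsilyl)benzene-1,3-diol | Cc1cc(O)c([Si](C)(C)C)c(O)c1
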